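In a one-step world you would multiply a rate constant by a time and be done, but this flask feeds its substrate through a gas that is being lost while it dissolves.

    gas phase ⇌ dissolved gas, rate k1*(csat - [dissolved gas]) (k1 = 3.00 × 10⁻⁴ s⁻¹, csat = 37 mM)
    substrate + dissolved gas ⇌ target (K2 = 47 L mol⁻¹, k2 = 0.00401 L mol⁻¹ s⁻¹)
    substrate ⇌ dormant form (K3 = 0.42, k3 = 1.83 × 10⁻⁵ s⁻¹)
    dissolved gas → decomposed reagent (k4 = 0.00102 s⁻¹)

substrate 0.062 M; gas phase 37 mM (held); time 2.0 h

* target at 2.0 h, in percent of the substrate charged
* concentration of dissolved gas in solution at 2.0 h, in percent of saturation

Transfer from the gas phase could deliver by 2.0 h at most 129% of the substrate charged into a solution kept empty, more than the charge, so supply looks ample. But decomposition on its own halves the dissolved gas in 0.19 h, faster than forward uptake on its own with the substrate as charged, at 0.77 h, and short against the 2.0 h run, so I replace the gas curve by a flat line. This is the held level, the quasi-steady concentration at which transfer in balances the losses: the transfer coefficient times saturation, divided by the sum of that coefficient, the decomposition constant, and the uptake rate constant times the substrate charged, 7.08 mM, or 19.1% of saturation.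

At that level uptake is pseudo-first-order, with a forward constant of 2.84 × 10⁻⁵ s⁻¹. The way back, the rate constant over the equilibrium constant, is 8.53 × 10⁻⁵ s⁻¹, faster than the forward one, so the target heads for 25.0% of the substrate charged, approached at the sum of the two constants. By 2.0 h that gives 14.0%. The line ignores the climb from empty, so I expect this figure to err high, and I also leave out the dormant form, whose forward half-life of 11 h is longer than the run.

The forecast, a little apart from mine, gives 13% of target and 21% of saturation, with the gas “at a low quasi-steady level”.

The simulation gives 12.8% of target and 20.9% of saturation. At 2.00 h the dissolved gas was being made 1.01 times as fast as it was used up, each step taken net, and it stood at 7.74 mM against the held level of 7.08 mM. Put the same level and the same approach to the same flask left until 5.0 h, and you reckon 21.7% of the substrate charged; that flask holds 20.5% of target.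

The rate constants belong to no real substance; the flask was simulated.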